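**Plan**
1. Cuts, in retrosynthetic order: the phenol O–benzyl mask. Then C3–C4 of the octacosanoyl chain, the bond between the β- and γ-carbons of the ester. Last, the two acyl–O bonds that install the acrylate and the active ester.
2. Enabling feature: the ester carbonyl C1 makes C2=C3 an acrylate, a radical acceptor open only at its terminal carbon C3. The rest of the chain, C4–C28, is hexacosanoic (cerotic) acid minus its carboxyl carbon, so the C25 primary radical is one decarboxylation away from a purchasable even-numbered fatty acid.
3. Forward: the arylethyl acrylate (C1–C3 plus the whole tyrosol part) and the N-hydroxyphthalimide ester of the C26 acid are each made in one step. They are joined C25 + C3 by a photoredox decarboxylative Giese addition, and hydrogenolysis of the benzyl ether ends the route.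
4. Rings: none is formed. The benzene ring is bought with the arylethanol.
5. Stereochemistry: the target has no stereocentre and no stereogenic double bond, so nothing has to be set or preserved.

Key step: step 3

Assumption: the SMILES holds no stereogenic element, so the request for a single enantiomer is met by the achiral compound itself.

Step 1
Reactants: 1 2-[4-(benzyloxy)phenyl]ethanol; 2 acryloyl chloride
Product: 3 2-[4-(benzyloxy)phenyl]ethyl acrylate
Conditions: Et3N (1.5 equiv), BHT (trace), CH2Cl2, 0 °C to rt
Reagents that add atoms: none
Why: O-acylation of a primary alcohol with an acid chloride and an amine base (Schotten–Baumann/Einhorn type) is fast at 0 °C, the alcohol is the only nucleophile because the phenol is already a benzyl ether, and no stereocentre is involved.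

Step 2
Reactants: 4 hexacosanoic acid (cerotic acid); 5 N-hydroxyphthalimide
Product: 6 1,3-dioxoisoindolin-2-yl hexacosanoate
Conditions: DIC (1.1 equiv), DMAP (10 mol %), THF–CH2Cl2, 35 °C
Reagents that add atoms: none
Why: Steglich-type carbodiimide esterification with DMAP as acyl-transfer catalyst turns the acid into its N-(acyloxy)phthalimide, the electron-accepting helper that leaves again in step 3, and gentle warming keeps the waxy acid in solution.

Step 3
Reactants: 6 1,3-dioxoisoindolin-2-yl hexacosanoate; 3 2-[4-(benzyloxy)phenyl]ethyl acrylate
Product: 9 2-[4-(benzyloxy)phenyl]ethyl octacosanoate (O-benzylbongardol), via pentacosyl radical 7 (not isolated), via alpha-ester radical 8 (not isolated)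
Conditions: Ru(bpy)3(PF6)2 (1 mol %), Hantzsch ester (1.5 equiv), 3 (1.5 equiv), degassed CH2Cl2, blue LEDs, 25–30 °C
Reagents that add atoms: none
Why: Photoexcited Ru(II) is reductively quenched by the Hantzsch ester, and the resulting Ru(I) passes one electron to the phthalimide of 6, whose radical anion breaks its N–O bond and loses CO2 to give the primary radical 7. Radical 7 is nucleophilic and adds to the unsubstituted terminal carbon of the electron-poor C=C of 3, which forms the C3–C4 bond and the ester-stabilised radical 8; 8 is electrophilic and takes a hydrogen atom from the Hantzsch ester (or is reduced and protonated) to give 9. The closest known reaction type is the photoredox decarboxylative Giese reaction of N-(acyloxy)phthalimides of primary fatty acids with acrylate esters. No ring is closed and no stereocentre is created. The step needs cross-coupling over homocoupling, terminal regiochemistry and a single addition: the polarity match of 7 with the acrylate and its low stationary concentration secure the first, the open CH2 terminus and the stabilisation of 8 by the ester carbonyl the second, and the polarity mismatch of 8 with further acrylate together with the fast hydrogen donor the third. The benzyl ether removes the weak phenolic O–H that could quench 7 or be acylated by 6.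

Step 4
Reactants: 9 2-[4-(benzyloxy)phenyl]ethyl octacosanoate
Product: 10 bongardol, 2-(4-hydroxyphenyl)ethyl octacosanoate
Conditions: H2 (1 atm), 10% Pd/C, THF–EtOAc, 35 °C
Reagents that add atoms: none
Why: Catalytic hydrogenolysis of a benzyl aryl ether over Pd/C cleaves only the benzylic C–O bond, because the ester oxygen sits on a homobenzylic carbon and the chain is saturated, and the neutral medium prevents ester exchange to the freed phenol.

**Compound list**
1 | 2-[4-(benzyloxy)phenyl]ethanol | OCCc1ccc(OCc2ccccc2)cc1 | starting material
2 | acryloyl chloride | C=CC(=O)Cl | starting material
3 | 2-[4-(benzyloxy)phenyl]ethyl acrylate | C=CC(=O)OCCc1ccc(OCc2ccccc2)cc1 | intermediate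
4 | hexacosanoic acid (cerotic acid) | CCCCCCCCCCCCCCCCCCCCCCCCCC(=O)O | starting material
5 | N-hydroxyphthalimide | ON1C(=O)c2ccccc2C1=O | starting material
6 | 1,3-dioxoisoindolin-2-yl hexacosanoate | CCCCCCCCCCCCCCCCCCCCCCCCCC(=O)ON1C(=O)c2ccccc2C1=O | intermediate
7 | pentacosyl radical | CCCCCCCCCCCCCCCCCCCCCCCC[CH2] | intermediate
8 | alpha-ester radical (1-{2-[4-(benzyloxy)phenyl]ethoxy}-1-oxooctacosan-2-yl) | CCCCCCCCCCCCCCCCCCCCCCCCCC[CH]C(=O)OCCc1ccc(OCc2ccccc2)cc1 | intermediate
9 | 2-[4-(benzyloxy)phenyl]ethyl octacosanoate (O-benzylbongardol) | CCCCCCCCCCCCCCCCCCCCCCCCCCCC(=O)OCCc1ccc(OCc2ccccc2)cc1 | intermediate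
10 | bongardol, 2-(4-hydroxyphenyl)ethyl octacosanoate | CCCCCCCCCCCCCCCCCCCCCCCCCCCC(=O)OCCc1ccc(O)cc1 | target

Total step count: 4. Longest linear sequence: 3 steps (1 → 3 → 9 → 10, or 4 → 6 → 9 → 10).

**Steps most likely to fail**

Step 3. The primary radical may be quenched by hydrogen transfer before it meets the acrylate. The adduct radical may add further acrylate (telomerisation). The waxy active ester may also fall out of solution under irradiation. The fallback replaces the alkene addition by a nickel-electrocatalytic doubly decarboxylative C(sp3)–C(sp3) cross-coupling of two redox-active esters, a union of two carbons of like polarity.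
- It sets out from 1 and 6.
- Alcohol 1 opens succinic anhydride (DMAP, Et3N, CH2Cl2) to give the half ester 4-{2-[4-(benzyloxy)phenyl]ethoxy}-4-oxobutanoic acid F1.
- F1 is coupled with 5 and DIC to give 2-[4-(benzyloxy)phenyl]ethyl 1,3-dioxoisoindolin-2-yl butanedioate F2.
- An excess of F2 is electrolysed with 6 in an undivided cell (Ni(II) with a tridentate N-ligand, NaI, DMF–THF, sacrificial zinc anode, carbon cathode, constant current).
- This should forge the same C3–C4 bond, and the fallback comes back to the route at 9.

Step 2. Activation may be slow because the acid is poorly soluble. Acyl migration within the carbodiimide adduct may consume the acid, and the active ester may hydrolyse during purification on silica. The fallback drops pre-activation altogether.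
- It sets out from 4 and 3.
- They are irradiated (400 nm LEDs, CH2Cl2) with a 9-arylacridine photocatalyst and a copper co-catalyst, a direct decarboxylative conjugate addition.
- Proton-coupled electron transfer inside the hydrogen-bonded acid–acridine complex releases radical 7 from the free acid.
- It comes back to the route at 9 and makes no compound outside the list (entry F0).

Step 4. The heterogeneous hydrogenolysis may stall because the waxy substrate is poorly soluble and coats the catalyst, and forcing conditions may begin to saturate the arene. The fallback avoids any deprotection.
- It sets out from 6.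
- Commercial tyrosol is acylated only at its primary hydroxyl with vinyl acrylate and immobilised Candida antarctica lipase B (MTBE, 40 °C) to give 2-(4-hydroxyphenyl)ethyl acrylate F3.
- F3 is submitted with 6 to the base-free conditions of step 3. The absence of base keeps the phenol protonated, so acyl transfer and oxa-Michael addition should stay slow.
- It comes back to the route directly at 10.

**Further compounds**
F1 | step 3 | 4-{2-[4-(benzyloxy)phenyl]ethoxy}-4-oxobutanoic acid | OC(=O)CCC(=O)OCCc1ccc(OCc2ccccc2)cc1
F2 | step 3 | 2-[4-(benzyloxy)phenyl]ethyl 1,3-dioxoisoindolin-2-yl butanedioate | O=C(CCC(=O)OCCc1ccc(OCc2ccccc2)cc1)ON1C(=O)c2ccccc2C1=O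
F0 | step 2 | none | none
F3 | step 4 | 2-(4-hydroxyphenyl)ethyl acrylate | C=CC(=O)OCCc1ccc(O)cc1
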